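The synthesis cuts ring B at C6'–C1' and C2'–C3'. This five-fold substituted ring divides into two parts. The four-carbon edge C3'–C4'–C5'–C6' (O, O, prenyl, H) is stored in a squarate-derived cyclobutenone. The two-carbon unit C1'=C2' is the double bond of an alkenylstannane already fixed to C2 of the finished (S)-chroman (rings A and C). In one flask a Stille coupling joins both pieces and heating turns the adduct into the arene, so no substitution on a crowded benzene is needed. The precursors are a racemic 4-chlorocyclobutenone and an (S,E)-alkenylstannane.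

Key step: step 17

Remark on the chemistry: the descriptor at C2 is read as (S). A 4'-oxygenated flavan can open at C2–O1 through a quinone methide, so strong acid, hot base and long-lived quinones are avoided after step 17.

Step 1
Reactants: 1 umbelliferone
Product: 2 7-hydroxychroman-2-one
Conditions: H2 (1 atm), Pd/C (10 wt%), EtOAc/AcOH, rt
Reagents that add atoms: none
Why: Catalytic hydrogenation over palladium saturates the conjugated C3=C4 bond of the coumarin much faster than the phenol ring or the lactone carbonyl, so the dihydrocoumarin should form cleanly.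

Step 2
Reactants: 2 7-hydroxychroman-2-one; 3 prenyl bromide
Product: 4 7-(3-methylbut-2-enyloxy)chroman-2-one
Conditions: K2CO3, acetone, reflux
Reagents that add atoms: none
Why: In this Williamson ether synthesis the only free phenol is alkylated at the primary carbon of the allylic bromide under mild carbonate conditions, while the lactone keeps O1 masked.

Step 3
Reactants: 4 7-(3-methylbut-2-enyloxy)chroman-2-one; 5 N,O-dimethylhydroxylamine hydrochloride
Product: 7 3-[2-hydroxy-4-(3-methylbut-2-enyloxy)phenyl]-N-methoxy-N-methylpropanamide, via chloromagnesium amide 6 (not isolated)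
Conditions: 5, iPrMgCl, THF, −20 °C; then 4, −20 → 0 °C; aq. NH4Cl
Reagents that add atoms: none
Why: The preformed magnesium amide opens the activated aryl lactone by acyl substitution (Weinreb amide formation), which at the same time frees the O1 phenol needed for the later ring closure.

Step 4
Reactants: 8 ethynylmagnesium bromide; 3 prenyl bromide
Product: 9 5-methylhex-4-en-1-yne
Conditions: CuCl (5 mol%), THF, 0 °C → rt; distillation
Reagents that add atoms: none
Why: Copper-catalysed allylic substitution by an alkynyl Grignard reagent takes place at the unhindered primary carbon of prenyl bromide and should give the skipped enyne as a distillable liquid.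

Step 5
Reactants: 9 5-methylhex-4-en-1-yne; 7 3-[2-hydroxy-4-(3-methylbut-2-enyloxy)phenyl]-N-methoxy-N-methylpropanamide
Product: 11 1-[2-hydroxy-4-(3-methylbut-2-enyloxy)phenyl]-8-methylnon-7-en-4-yn-3-one, via lithium acetylide 10 (not isolated)
Conditions: 9 (2.5 equiv), nBuLi (2.4 equiv), THF, −78 °C; then 7, −78 → −20 °C; aq. NH4Cl
Reagents that add atoms: none
Why: In this Weinreb ketone synthesis one equivalent of acetylide is spent on the phenol and the next adds once to the amide, and the chelated tetrahedral adduct lasts until the quench, so no tertiary alcohol should form and the base-sensitive skipped ynone is released only on neutral work-up.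

Step 6
Reactants: 11 1-[2-hydroxy-4-(3-methylbut-2-enyloxy)phenyl]-8-methylnon-7-en-4-yn-3-one
Product: 12 (R)-1-[2-hydroxy-4-(3-methylbut-2-enyloxy)phenyl]-8-methylnon-7-en-4-yn-3-ol
Conditions: RuCl[(R,R)-TsDPEN](p-cymene) (1 mol%), HCO2H/Et3N (5:2), CH2Cl2, rt
Reagents that add atoms: none
Why: In this Noyori–Ikariya asymmetric transfer hydrogenation the (R,R)-diamine complex delivers hydride to the carbonyl face that places the alkynyl pi system next to the arene ligand, which for alkyl alkynyl ketones gives the (R)-propargylic alcohol and so sets the carbon that becomes C2 without touching alkyne, alkenes or phenol.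

Step 7
Reactants: 12 (R)-1-[2-hydroxy-4-(3-methylbut-2-enyloxy)phenyl]-8-methylnon-7-en-4-yn-3-ol
Product: 13 (S)-2-(5-methylhex-4-en-1-ynyl)-7-(3-methylbut-2-enyloxy)chroman
Conditions: PPh3, DIAD, THF (0.02 M), 0 °C → rt
Reagents that add atoms: none
Why: In this intramolecular Mitsunobu etherification the phenol displaces the oxyphosphonium group in a 6-exo-tet SN2 process with inversion, so the (R)-alcohol should give the (S)-configured C2 of ring C.

Step 8
Reactants: 13 (S)-2-(5-methylhex-4-en-1-ynyl)-7-(3-methylbut-2-enyloxy)chroman
Product: 14 (S)-6-(2-methylbut-3-en-2-yl)-2-(5-methylhex-4-en-1-ynyl)chroman-7-ol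
Conditions: PhNEt2, 190 °C, argon, sealed tube
Reagents that add atoms: none
Why: The [3,3] shift of this aromatic Claisen rearrangement delivers the tertiary end of the O-prenyl group to an ortho carbon and should choose C6, which is para to the donor O1 and far less crowded than C8 between two oxygens (the pattern known for 2-alkoxy-4-prenyloxyarenes), while the ring-bound C2–O1 bond cannot adopt the geometry for a competing propargyl shift and the basic solvent suppresses acid-induced cyclisation of the product.

Step 9
Reactants: 14 (S)-6-(2-methylbut-3-en-2-yl)-2-(5-methylhex-4-en-1-ynyl)chroman-7-ol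
Product: 15 (S)-7-(tert-butyldimethylsilyloxy)-6-(2-methylbut-3-en-2-yl)-2-(5-methylhex-4-en-1-ynyl)chroman
Conditions: TBSCl, imidazole, DMF, rt → 40 °C
Reagents that add atoms: TBSCl, CC(C)(C)[Si](C)(C)Cl
Why: Standard silylation of the hindered but acidic phenol shields O7 from ketene capture in step 17 and from the oxidant of step 18.

Step 10
Reactants: 15 (S)-7-(tert-butyldimethylsilyloxy)-6-(2-methylbut-3-en-2-yl)-2-(5-methylhex-4-en-1-ynyl)chroman; 16 tributyltin hydride
Product: 17 (S)-7-(tert-butyldimethylsilyloxy)-6-(2-methylbut-3-en-2-yl)-2-[(1E)-5-methyl-1-(tributylstannyl)hexa-1,4-dienyl]chroman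
Conditions: Mo(CO)3(CNtBu)3 (5 mol%), hydroquinone (10 mol%), THF, 60 °C; Et3N-washed silica
Reagents that add atoms: none
Why: Molybdenum-catalysed hydrostannation adds H and Sn to the same face of the alkyne and, unlike the palladium-catalysed version that follows sterics at a branched propargylic carbon, places tin on the alkyne carbon polarised by the neighbouring C2–O1 bond, which should give the (E)-stannane with H cis to tin and leave the isolated alkenes untouched.

Step 11
Reactants: 18 dimethyl squarate
Product: 19 4-hydroxy-2,3-dimethoxycyclobut-2-en-1-one (racemic)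
Conditions: LiAlH(OtBu)3 (1.05 equiv), THF, −78 → −40 °C; aq. potassium sodium tartrate
Reagents that add atoms: none
Why: The bulky mild hydride reduces one of the two equivalent, highly electrophilic carbonyl groups and stops there because the remaining carbonyl is a deactivated vinylogous ester (chemoselective 1,2-reduction), and the racemic new centre is destroyed later.

Step 12
Reactants: 19 4-hydroxy-2,3-dimethoxycyclobut-2-en-1-one
Product: 20 4-(tert-butyldimethylsilyloxy)-2,3-dimethoxycyclobut-2-en-1-one
Conditions: TBSCl, imidazole, CH2Cl2, 0 °C → rt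
Reagents that add atoms: TBSCl, CC(C)(C)[Si](C)(C)Cl
Why: Silyl ether formation turns the secondary hydroxyl into a poor leaving group, so that only the tertiary alcohol made in the next step can ionise.

Step 13
Reactants: 20 4-(tert-butyldimethylsilyloxy)-2,3-dimethoxycyclobut-2-en-1-one; 21 allylmagnesium bromide
Product: 23 3-allyl-4-(tert-butyldimethylsilyloxy)-2-methoxycyclobut-2-en-1-one, via tertiary carbinol 22 (not isolated)
Conditions: THF, −78 °C; then 1 M aq. HCl, 0 °C, short contact
Reagents that add atoms: water, O
Why: The Grignard reagent adds 1,2 to the only carbonyl (direct attack at C3 with loss of methoxide would give the same product), and acid then ionises the tertiary alcohol with help from the C3 methoxy group so that hydrolysis moves the carbonyl to C3 (a vinylogous-ester carbonyl transposition of the Stork–Danheiser type), which leaves methoxy next to C=O, allyl on the beta carbon and the silyl ether intact.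

Step 14
Reactants: 23 3-allyl-4-(tert-butyldimethylsilyloxy)-2-methoxycyclobut-2-en-1-one; 24 2-methylbut-2-ene
Product: 25 4-(tert-butyldimethylsilyloxy)-2-methoxy-3-(3-methylbut-2-enyl)cyclobut-2-en-1-one
Conditions: 24 (excess), second-generation Grubbs catalyst RuCl2(H2IMes)(PCy3)(=CHPh) (3 mol%), 1,4-benzoquinone (10 mol%), CH2Cl2, 40 °C
Reagents that add atoms: none
Why: Olefin cross metathesis in excess 2-methylbut-2-ene exchanges =CH2 for =CMe2 (the standard allyl-to-prenyl conversion), avoids the 1,1-dimethylallyl adduct that a prenyl Grignard reagent would give by attack through its tertiary end, and spares the tetrasubstituted electron-poor ring alkene.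

Step 15
Reactants: 25 4-(tert-butyldimethylsilyloxy)-2-methoxy-3-(3-methylbut-2-enyl)cyclobut-2-en-1-one
Product: 26 4-hydroxy-2-methoxy-3-(3-methylbut-2-enyl)cyclobut-2-en-1-one
Conditions: TBAF/AcOH (1:1), THF, 0 °C
Reagents that add atoms: none
Why: Fluoride cleaves the Si–O bond (fluoride desilylation), and the acetic acid buffer keeps the medium near neutral so that neither acid-triggered loss of methanol to the cyclobutenedione nor a base-induced shift of the skipped alkene sets in.

Step 16
Reactants: 26 4-hydroxy-2-methoxy-3-(3-methylbut-2-enyl)cyclobut-2-en-1-one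
Product: 27 4-chloro-2-methoxy-3-(3-methylbut-2-enyl)cyclobut-2-en-1-one (racemic)
Conditions: Me2C=C(Cl)NMe2, CH2Cl2, 0 °C; used at once
Reagents that add atoms: 1-chloro-N,N,2-trimethylprop-1-en-1-amine, CC(C)=C(Cl)N(C)C
Why: The alpha-chloroenamine converts the alcohol into an alkoxyiminium chloride that collapses to the chloride and a neutral amide without free HCl (deoxychlorination under neutral conditions), so the prenyl alkene and the enol ether should survive, and the lack of stereocontrol is irrelevant because C4 becomes the sp2 carbon C6'.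

Step 17
Reactants: 27 4-chloro-2-methoxy-3-(3-methylbut-2-enyl)cyclobut-2-en-1-one; 17 (S,E)-alkenylstannane
Product: 31 (S)-7-(tert-butyldimethylsilyloxy)-2-[3-hydroxy-4-methoxy-2,5-bis(3-methylbut-2-enyl)phenyl]-6-(2-methylbut-3-en-2-yl)chroman, via 4-alkenylcyclobutenone 28 (not isolated), via dienylketene 29 (not isolated), via cyclohexadienone 30 (not isolated)
Conditions: PdCl2(PhCN)2 (5 mol%), P(2-furyl)3 (10 mol%), CuI (10 mol%), dioxane, 50 °C; then 100 °C
Reagents that add atoms: none
Why: Zerovalent palladium, formed in the flask from PdCl2(PhCN)2 and P(2-furyl)3, inserts into the allylic, alpha-keto C4–Cl bond of 27, the alkenyl group of 17 is handed over with retention of geometry (CuI helps the transfer from the alpha-branched tin centre), and reductive elimination at the CH terminus of the oxocyclobutenyl ligand forms C6'–C1' in 28. On heating to 100 °C the strained ring of 28 opens and re-closes in a conrotatory four-electron equilibrium, and only the isomer of 29 that holds C1' cis to the ketene unit can react further. Ring B then closes by a disrotatory six-electron electrocyclisation in which C2' bonds to the ketene carbon C3', and enolisation of 30 makes the sequence irreversible and delivers the 3'-phenol next to the 4'-methoxy group. The closest known reaction type is the palladium-catalysed coupling of 4-chlorocyclobutenones with alkenylstannanes followed by thermal benzannulation to phenols. No lasting stereocentre is created, since C4 of 27 and C2' of 30 end as sp2 carbons, and C2 of the chroman is a spectator under these neutral conditions. The step needs coupling at C4 rather than at the methoxy-bearing C2, which is secured because the latter would create a quaternary centre, and it needs an unhindered closure, which is secured because tin and H were added to the same alkyne face so that the inner position at C2' carries only H.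

Step 18
Reactants: 31 (S)-3'-hydroxy-4'-methoxyflavan silyl ether
Product: 33 (S)-7-(tert-butyldimethylsilyloxy)-2-[3,4-dihydroxy-2,5-bis(3-methylbut-2-enyl)phenyl]-6-(2-methylbut-3-en-2-yl)chroman, via ortho-quinone 32 (not isolated)
Conditions: IBX (1.1 equiv), DMF, 0 °C, dark; then aq. Na2S2O4, 0 °C, same flask
Reagents that add atoms: IBX, O=C1OI(=O)(O)c2ccccc12
Why: IBX binds the free 3'-phenol and transfers oxygen to the electron-rich ortho carbon C4', methanol is lost to give the ortho-quinone (oxidative demethylation of a guaiacol), and dithionite reduces it at once to the catechol, the low temperature and short quinone lifetime being chosen to prevent tautomerisation to quinone methides that would endanger C2 and the prenyl groups.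

Step 19
Reactants: 33 (S)-catechol silyl ether
Product: 34 target, (S)-2-[3,4-dihydroxy-2,5-bis(3-methylbut-2-enyl)phenyl]-6-(2-methylbut-3-en-2-yl)chroman-7-ol
Conditions: TBAF/AcOH (1:1), THF, 0 °C, argon
Reagents that add atoms: none
Why: Buffered fluoride cleaves the aryl silyl ether quickly at 0 °C (fluoride desilylation), and the near-neutral medium avoids both acid-induced cyclisation of the ortho-prenyl phenols and base-induced opening of the C2–O1 bond, so the (S) configuration should be kept.

Compound list
1 | umbelliferone (7-hydroxy-2H-chromen-2-one) | O=c1ccc2ccc(O)cc2o1 | starting material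
2 | 7-hydroxychroman-2-one | O=C1CCc2ccc(O)cc2O1 | intermediate
3 | prenyl bromide (1-bromo-3-methylbut-2-ene) | CC(C)=CCBr | starting material
4 | 7-(3-methylbut-2-enyloxy)chroman-2-one | O=C1CCc2ccc(OCC=C(C)C)cc2O1 | intermediate
5 | N,O-dimethylhydroxylamine hydrochloride | CNOC.Cl | starting material
6 | chloromagnesium N-methoxy-N-methylamide (not isolated) | CON(C)[Mg]Cl | intermediate
7 | 3-[2-hydroxy-4-(3-methylbut-2-enyloxy)phenyl]-N-methoxy-N-methylpropanamide | CON(C)C(=O)CCc1ccc(OCC=C(C)C)cc1O | intermediate
8 | ethynylmagnesium bromide | C#C[Mg]Br | starting material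
9 | 5-methylhex-4-en-1-yne | C#CCC=C(C)C | intermediate
10 | lithium 5-methylhex-4-en-1-ynide (not isolated) | [Li]C#CCC=C(C)C | intermediate
11 | 1-[2-hydroxy-4-(3-methylbut-2-enyloxy)phenyl]-8-methylnon-7-en-4-yn-3-one | CC(C)=CCC#CC(=O)CCc1ccc(OCC=C(C)C)cc1O | intermediate
12 | (R)-1-[2-hydroxy-4-(3-methylbut-2-enyloxy)phenyl]-8-methylnon-7-en-4-yn-3-ol | O[C@H](CCc1ccc(OCC=C(C)C)cc1O)C#CCC=C(C)C | intermediate
13 | (S)-2-(5-methylhex-4-en-1-ynyl)-7-(3-methylbut-2-enyloxy)chroman | CC(C)=CCOc1ccc2c(c1)O[C@H](C#CCC=C(C)C)CC2 | intermediate
14 | (S)-6-(2-methylbut-3-en-2-yl)-2-(5-methylhex-4-en-1-ynyl)chroman-7-ol | C=CC(C)(C)c1cc2c(cc1O)O[C@H](C#CCC=C(C)C)CC2 | intermediate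
15 | (S)-7-(tert-butyldimethylsilyloxy)-6-(2-methylbut-3-en-2-yl)-2-(5-methylhex-4-en-1-ynyl)chroman | C=CC(C)(C)c1cc2c(cc1O[Si](C)(C)C(C)(C)C)O[C@H](C#CCC=C(C)C)CC2 | intermediate
16 | tributyltin hydride | CCCC[SnH](CCCC)CCCC | starting material
17 | (S)-7-(tert-butyldimethylsilyloxy)-6-(2-methylbut-3-en-2-yl)-2-[(1E)-5-methyl-1-(tributylstannyl)hexa-1,4-dienyl]chroman (H cis to Sn) | C=CC(C)(C)c1cc2c(cc1O[Si](C)(C)C(C)(C)C)O[C@H](/C([Sn](CCCC)(CCCC)CCCC)=C\CC=C(C)C)CC2 | intermediate
18 | dimethyl squarate | COC1=C(OC)C(=O)C1=O | starting material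
19 | 4-hydroxy-2,3-dimethoxycyclobut-2-en-1-one (racemic) | COC1=C(OC)C(=O)C1O | intermediate
20 | 4-(tert-butyldimethylsilyloxy)-2,3-dimethoxycyclobut-2-en-1-one (racemic) | COC1=C(OC)C(=O)C1O[Si](C)(C)C(C)(C)C | intermediate
21 | allylmagnesium bromide | C=CC[Mg]Br | starting material
22 | 1-allyl-4-(tert-butyldimethylsilyloxy)-2,3-dimethoxycyclobut-2-en-1-ol (diastereomer mixture, not isolated) | C=CCC1(O)C(OC)=C(OC)C1O[Si](C)(C)C(C)(C)C | intermediate
23 | 3-allyl-4-(tert-butyldimethylsilyloxy)-2-methoxycyclobut-2-en-1-one (racemic) | C=CCC1=C(OC)C(=O)C1O[Si](C)(C)C(C)(C)C | intermediate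
24 | 2-methylbut-2-ene | CC=C(C)C | starting material
25 | 4-(tert-butyldimethylsilyloxy)-2-methoxy-3-(3-methylbut-2-enyl)cyclobut-2-en-1-one (racemic) | CC(C)=CCC1=C(OC)C(=O)C1O[Si](C)(C)C(C)(C)C | intermediate
26 | 4-hydroxy-2-methoxy-3-(3-methylbut-2-enyl)cyclobut-2-en-1-one (racemic) | CC(C)=CCC1=C(OC)C(=O)C1O | intermediate
27 | 4-chloro-2-methoxy-3-(3-methylbut-2-enyl)cyclobut-2-en-1-one (racemic) | O=C1C(OC)=C(CC=C(C)C)C1Cl | intermediate
28 | 4-alkenylcyclobutenone: C4 of the cyclobutenone bonded to C1' in place of tin, (S) at C2, (Z) alkene by CIP with unchanged geometry, both epimers at C4 (not isolated) | C=CC(C)(C)c1cc2c(cc1O[Si](C)(C)C(C)(C)C)O[C@H](/C(C3C(=O)C(OC)=C3CC=C(C)C)=C\CC=C(C)C)CC2 | intermediate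
29 | dienylketene O=C3'=C4'(OMe)–C5'(prenyl)=C6'H–C1'=C2'H(prenyl), C1' cis to the ketene unit, (S) at C2 (not isolated) | C=CC(C)(C)c1cc2c(cc1O[Si](C)(C)C(C)(C)C)O[C@H](/C(/C=C(CC=C(C)C)\C(OC)=C=O)=C\CC=C(C)C)CC2 | intermediate
30 | cyclohexa-2,4-dienone tautomer of 31, sp3 C2' bearing H and prenyl, (S) at C2 (not isolated) | C=CC(C)(C)c1cc2c(cc1O[Si](C)(C)C(C)(C)C)O[C@H](C3=CC(CC=C(C)C)=C(OC)C(=O)C3CC=C(C)C)CC2 | intermediate
31 | (S)-7-(tert-butyldimethylsilyloxy)-2-[3-hydroxy-4-methoxy-2,5-bis(3-methylbut-2-enyl)phenyl]-6-(2-methylbut-3-en-2-yl)chroman | C=CC(C)(C)c1cc2c(cc1O[Si](C)(C)C(C)(C)C)O[C@H](c1cc(CC=C(C)C)c(OC)c(O)c1CC=C(C)C)CC2 | intermediate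
32 | ring B 3',4'-ortho-quinone of 33, (S) at C2 (not isolated) | C=CC(C)(C)c1cc2c(cc1O[Si](C)(C)C(C)(C)C)O[C@H](C3=C(CC=C(C)C)C(=O)C(=O)C(CC=C(C)C)=C3)CC2 | intermediate
33 | (S)-7-(tert-butyldimethylsilyloxy)-2-[3,4-dihydroxy-2,5-bis(3-methylbut-2-enyl)phenyl]-6-(2-methylbut-3-en-2-yl)chroman | C=CC(C)(C)c1cc2c(cc1O[Si](C)(C)C(C)(C)C)O[C@H](c1cc(CC=C(C)C)c(O)c(O)c1CC=C(C)C)CC2 | intermediate
34 | (S)-2-[3,4-dihydroxy-2,5-bis(3-methylbut-2-enyl)phenyl]-6-(2-methylbut-3-en-2-yl)chroman-7-ol (CNP0118330.1) | C=CC(C)(C)c1cc2c(cc1O)O[C@H](c1cc(CC=C(C)C)c(O)c(O)c1CC=C(C)C)CC2 | target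

Total step count: 19 (ten for the stannane including one for the enyne, six for the chloride, three from the union to the target).
Longest linear sequence: 12 steps (1, 2, 3, 5, 6, 7, 8, 9, 10, 17, 18, 19).

Steps most likely to fail

1. Step 17.
- **Risk:** Transfer of the alkenyl group from the alpha-branched, trisubstituted tin centre to palladium may be slower than the decay of the chloride (methoxy-assisted ionisation followed by loss of the methyl group). It may also be slower than protodestannylation.
- **Fallback:** The transferring metal is changed and the coupling is separated from the ring expansion. Setting out from 17, tin–lithium exchange (nBuLi, THF, −78 °C) gives the alkenyllithium F1. ZnCl2 converts it at −78 °C into the alkenylzinc chloride F2. A Negishi coupling with 27 (Pd2(dba)3, P(2-furyl)3, THF, −20 °C → rt) runs well below the temperature at which the chloride decays. It comes back to the route at 28, which is isolated and then heated in toluene at 100 °C to give 31.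

2. Step 10.
- **Risk:** Regiocontrol may erode, because steric pressure from the branched C2 can push tin to the distal alkyne carbon.
- **Fallback:** Copper hydride places the metal and tin is introduced afterwards. Setting out from 15, CuCl, Xantphos, NaOtBu and HBpin (toluene, rt) add Cu–H syn, with copper on the carbon next to the C2–O1 bond. Copper is then exchanged for boron to give the alkenylboronate F3. Iododeboronation with retention (NaOH, I2, THF, 0 °C) gives the alkenyl iodide F4, which can be freed from any regioisomer on ordinary silica. Stannylation with (Bu3Sn)2 under catalysis by zerovalent palladium (Pd(PPh3)4, toluene, 90 °C) comes back to the route at 17.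

3. Step 18.
- **Risk:** The ortho-quinone may live long enough to tautomerise, which would cause loss of configurational integrity at C2 or ring closure of a prenyl group onto oxygen. Oxygen may also be delivered to the prenyl-bearing ortho carbon C2'.
- **Fallback:** A non-oxidative, chelation-assisted dealkylation replaces the oxidation. Setting out from 31, AlCl3 (1.1 equiv) and pyridine (4.5 equiv) in CH2Cl2 at reflux tie aluminium to the 3'-phenoxide and the neighbouring methoxy oxygen, and pyridine takes the methyl group by SN2. The excess base keeps the medium free of acid and the aluminium away from O1. Work-up with aqueous potassium sodium tartrate comes back to the route at 33 (no new compound: F0).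

Further compounds
F1 | step 17 | (S)-7-(tert-butyldimethylsilyloxy)-2-[(1Z)-1-lithio-5-methylhexa-1,4-dienyl]-6-(2-methylbut-3-en-2-yl)chroman (H cis to Li) | C=CC(C)(C)c1cc2c(cc1O[Si](C)(C)C(C)(C)C)O[C@H](/C([Li])=C\CC=C(C)C)CC2
F2 | step 17 | (S)-7-(tert-butyldimethylsilyloxy)-2-[(1E)-1-(chlorozincio)-5-methylhexa-1,4-dienyl]-6-(2-methylbut-3-en-2-yl)chroman (H cis to Zn) | C=CC(C)(C)c1cc2c(cc1O[Si](C)(C)C(C)(C)C)O[C@H](/C([Zn]Cl)=C\CC=C(C)C)CC2
F3 | step 10 | (S)-7-(tert-butyldimethylsilyloxy)-2-[(1Z)-5-methyl-1-(4,4,5,5-tetramethyl-1,3,2-dioxaborolan-2-yl)hexa-1,4-dienyl]-6-(2-methylbut-3-en-2-yl)chroman (H cis to B) | C=CC(C)(C)c1cc2c(cc1O[Si](C)(C)C(C)(C)C)O[C@H](/C(B3OC(C)(C)C(C)(C)O3)=C\CC=C(C)C)CC2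
F4 | step 10 | (S)-7-(tert-butyldimethylsilyloxy)-2-[(1E)-1-iodo-5-methylhexa-1,4-dienyl]-6-(2-methylbut-3-en-2-yl)chroman (H cis to I) | C=CC(C)(C)c1cc2c(cc1O[Si](C)(C)C(C)(C)C)O[C@H](/C(I)=C\CC=C(C)C)CC2
F0 | step 18 | none | none
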